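**Plan**

1. Labels: ring C1 (bears C7H2OAc), C2 (=CH), C3 (CHOH), C4 and C5 (oxirane carbons, C4 quaternary), C6 (C=O); side chain C1'–C12'.
2. Cuts, in retrosynthetic order: acetate O–acyl; C1–C7 (Morita–Baylis–Hillman with CH2O); C2–C3 (closure of the cyclohexenone ring, Nozaki–Hiyama–Kishi); C3'–C4' (Suzuki–Miyaura); C4–C1' (alkenylalane + but-2-ynal); C5–C6 (acetylide + 3-bromoacrolein).
3. Forward: the open chain C2–C1–C6–C5–C4(–C3)(–C1') is built first, the oxirane ring (C4–C5–O) is made on it, the tetraene chain is joined at C3', the six-membered ring is closed last but three, then C7 and the acetate are added.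
4. Stereochemistry: C1', C4 and C5 are set together in one Sharpless kinetic resolution (L-(+)-DIPT); C3 is relayed from the oxirane during ring closure; alkene geometries come from syn-hydroalumination, Still–Gennari olefination, carboalumination and syn-borylcupration.
5. Enabling feature: C3 lies between the enone β-carbon C2 and the fully substituted oxirane carbon C4. The oxirane ring holds C3 (on C4) and C6 (on C5) cis, so a formyl group at C3 and a (Z)-β-metallated enone on C6 can only meet to form the cyclohexenone ring, and the C4–O dipole biases the face of the C3 aldehyde.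

Key step: step 17

Remark: C6 is carried as a mixture of both epimers from step 7 to step 15 (it becomes the ketone in step 16), and C1' is racemic until the resolution in step 11; the SMILES leave such centres undefined.

**Side chain (steps 1–6)**

Step 1
Reactants: 1 4-pentyn-1-ol; 2 methyl 2-[bis(2,2,2-trifluoroethoxy)phosphoryl]propanoate
Product: 4 methyl (Z)-2-methylhept-2-en-6-ynoate, via 4-pentynal 3 (not isolated)
Conditions: TEMPO (cat.), PhI(OAc)2, CH2Cl2, rt; aqueous wash, dried solution of 3; then 2, KN(SiMe3)2, 18-crown-6, THF, −78 °C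
Reagents that add atoms: none
Why: The nitroxyl-catalysed oxidation stops at the aldehyde and leaves the alkyne alone, and the Still–Gennari variant of the Horner–Wadsworth–Emmons reaction should give the Z trisubstituted enoate that fixes the C10'=C11' geometry.

Step 2
Reactants: 4 methyl (Z)-2-methylhept-2-en-6-ynoate
Product: 5 (Z)-2-methylhept-2-en-6-yn-1-ol
Conditions: iBu2AlH, CH2Cl2, −78 to 0 °C; aqueous potassium sodium tartrate
Reagents that add atoms: none
Why: 1,2-Reduction of the conjugated ester by the aluminium hydride should give the allylic alcohol without touching the Z alkene or the alkyne.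

Step 3
Reactants: 5 (Z)-2-methylhept-2-en-6-yn-1-ol
Product: 6 tert-butyl{[(Z)-2-methylhept-2-en-6-yn-1-yl]oxy}diphenylsilane
Conditions: tBuPh2SiCl, imidazole, CH2Cl2, rt
Reagents that add atoms: tert-butyl(chloro)diphenylsilane, CC(C)(C)[Si](Cl)(c1ccccc1)c1ccccc1
Why: Standard silylation of a primary alcohol; the acid-stable TBDPS group is chosen so that it survives the later selective loss of triethylsilyl groups.

Step 4
Reactants: 6 tert-butyl{[(Z)-2-methylhept-2-en-6-yn-1-yl]oxy}diphenylsilane
Product: 8 tert-butyl{[(2Z,6E)-7-iodo-2,6-dimethylhepta-2,6-dien-1-yl]oxy}diphenylsilane, via alkenylalane 7 (not isolated)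
Conditions: Me3Al, Cp2ZrCl2 (0.25 equiv), CH2Cl2, 0 °C to rt; then I2, THF, −30 °C
Reagents that add atoms: trimethylaluminium, C[Al](C)C; iodine, II
Why: Zirconium-catalysed Negishi carboalumination adds methyl and aluminium syn across the terminal alkyne with methyl on the inner carbon, and iodinolysis with retention should give the E iodide (C6'=C7').

Step 5
Reactants: 8 tert-butyl{[(2Z,6E)-7-iodo-2,6-dimethylhepta-2,6-dien-1-yl]oxy}diphenylsilane; 9 (E)-1,2-bis(tributylstannyl)ethene (3 equiv)
Product: 10 tributyl[(1E,3E,7Z)-9-(tert-butyldiphenylsilyloxy)-4,8-dimethylnona-1,3,7-trien-1-yl]stannane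
Conditions: Pd(MeCN)2Cl2 (cat.), DMF, rt, dark
Reagents that add atoms: none
Why: Stille coupling with retention at both alkenes; the excess of the distannane keeps the reaction at the mono-coupling stage and delivers the C4'=C5' unit as an E dienylstannane.

Step 6
Reactants: 10 tributyl[(1E,3E,7Z)-9-(tert-butyldiphenylsilyloxy)-4,8-dimethylnona-1,3,7-trien-1-yl]stannane
Product: 11 tert-butyl{[(2Z,6E,8E)-9-iodo-2,6-dimethylnona-2,6,8-trien-1-yl]oxy}diphenylsilane
Conditions: I2, CH2Cl2, −78 to 0 °C, dark
Reagents that add atoms: iodine, II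
Why: Iododestannylation is an ipso substitution with retention and is much faster than addition of iodine to the other alkenes.

**Core (steps 7–20)**

Step 7
Reactants: 12 ethyl (Z)-3-bromoprop-2-enoate; 13 ethyl propiolate
Product: 15 ethyl (Z)-6-bromo-4-hydroxyhex-5-en-2-ynoate (racemic), via (Z)-3-bromoprop-2-enal 14 (not isolated)
Conditions: 12, iBu2AlH (1.0 equiv), CH2Cl2, −78 °C, cold aqueous potassium sodium tartrate, dried cold solution of 14; added to 13 + LiN(SiMe3)2, THF, −78 °C; AcOH quench
Reagents that add atoms: none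
Why: Partial reduction at low temperature gives the geometrically labile Z aldehyde, which is trapped cold by 1,2-addition of the lithium acetylide of 13; this joins C6 to C5, and the new carbinol C6 is formed without control because it is oxidised later.

Step 8
Reactants: 15 ethyl (Z)-6-bromo-4-hydroxyhex-5-en-2-ynoate
Product: 16 ethyl (Z)-6-bromo-4-(triethylsilyloxy)hex-5-en-2-ynoate
Conditions: Et3SiOTf, 2,6-lutidine, CH2Cl2, −78 °C
Reagents that add atoms: triethylsilyl trifluoromethanesulfonate, CC[Si](CC)(CC)OS(=O)(=O)C(F)(F)F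
Why: Fast silylation with a hindered, non-nucleophilic base avoids the base-mediated isomerisation of the γ-hydroxy ynoate to a γ-oxo enoate.

Step 9
Reactants: 16 ethyl (Z)-6-bromo-4-(triethylsilyloxy)hex-5-en-2-ynoate; 17 but-2-ynal
Product: 20 (2E,5Z)-6-bromo-2-(1-hydroxybut-2-yn-1-yl)-4-(triethylsilyloxy)hexa-2,5-dien-1-ol (mixture of diastereomers), via vinylalane 18 (not isolated), via hydroxy ester 19 (not isolated)
Conditions: iBu2AlH, N-methylmorpholine N-oxide, THF, 0 °C; then 17, −78 °C to rt; then iBu2AlH (3 equiv), −78 to 0 °C; aqueous potassium sodium tartrate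
Reagents that add atoms: none
Why: Syn 1,4-hydroalumination of the ynoate (vinylalumination) puts aluminium on C4 and hydrogen on C5, the alkenylalane adds to the aldehyde so that the ester carbon C3 and C6 end up cis on the C4=C5 alkene, and further hydride reduces the ester to the primary allylic alcohol; C1' is formed racemic and is resolved in step 11.

Step 10
Reactants: 20 (2E,5Z)-6-bromo-2-(1-hydroxybut-2-yn-1-yl)-4-(triethylsilyloxy)hexa-2,5-dien-1-ol
Product: 21 (2E,5Z)-6-bromo-2-(1-hydroxybut-2-yn-1-yl)-1,4-bis(triethylsilyloxy)hexa-2,5-diene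
Conditions: Et3SiCl (1.05 equiv), imidazole, CH2Cl2, −20 °C
Reagents that add atoms: chlorotriethylsilane, CC[Si](CC)(CC)Cl
Why: The primary hydroxyl is silylated much faster than the secondary one, which leaves only the C1' hydroxyl free to direct the epoxidation.

Step 11
Reactants: 21 (2E,5Z)-6-bromo-2-(1-hydroxybut-2-yn-1-yl)-1,4-bis(triethylsilyloxy)hexa-2,5-diene
Product: 22 (S)-1-{(2S,3S)-3-[(Z)-3-bromo-1-(triethylsilyloxy)prop-2-enyl]-2-[(triethylsilyloxy)methyl]oxiran-2-yl}but-2-yn-1-ol (both C6 epimers)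
Conditions: Ti(OiPr)4, L-(+)-diisopropyl tartrate, tBuOOH (0.55 equiv), 4 Å molecular sieves, CH2Cl2, −20 °C; stopped near half conversion, unreacted (R)-carbinol separated
Reagents that add atoms: tert-butyl hydroperoxide, CC(C)(C)OO
Why: Sharpless asymmetric epoxidation run as a kinetic resolution: with the L-(+)-tartrate only the (S)-carbinol should be epoxidised at a useful rate, on the alkene face that gives the erythro epoxy alcohol, so C1', C4 and C5 are set in one catalytic event while the alkyne and the vinyl bromide, which are not allylic to a free hydroxyl, stay untouched.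

Step 12
Reactants: 22 epoxy alcohol
Product: 23 tert-butyldimethylsilyl ether of 22 at the C1' oxygen
Conditions: tBuMe2SiOTf, 2,6-lutidine, CH2Cl2, −78 °C
Reagents that add atoms: tert-butyldimethylsilyl trifluoromethanesulfonate, CC(C)(C)[Si](C)(C)OS(=O)(=O)C(F)(F)F
Why: Silyl triflate with a hindered base silylates the hindered secondary carbinol at low temperature without opening the oxirane.

Step 13
Reactants: 23 silyl ether
Product: 24 alkenylboronate: the but-2-ynyl group of 23 converted into an (Z)-3-(pinacolboryl)but-2-enyl group (B on C3', trans to C1'; methyl cis to C1')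
Conditions: B2pin2, CuCl (cat.), PCy3 (cat.), NaOtBu (cat.), MeOH, THF, rt
Reagents that add atoms: bis(pinacolato)diboron, CC1(C)OB(OC1(C)C)B1OC(C)(C)C(C)(C)O1
Why: Copper-catalysed syn borylcupration followed by protonation (formal hydroboration): the propargylic C–O bond and the bulk at C1' both send copper to C2' and boron to C3', which should give the Z trisubstituted alkenylboronate.

Step 14
Reactants: 24 alkenylboronate; 11 tert-butyl{[(2Z,6E,8E)-9-iodo-2,6-dimethylnona-2,6,8-trien-1-yl]oxy}diphenylsilane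
Product: 25 tetraene: 24 with the boryl group replaced by the C4'–C12' chain (2'E,4'E,6'E,10'Z; C12' oxygen as TBDPS ether)
Conditions: Pd(dppf)Cl2 (cat.), Cs2CO3, DMF/H2O, rt, dark
Reagents that add atoms: none
Why: Suzuki–Miyaura coupling with retention at both alkene partners; at room temperature the dienyl iodide should add to zerovalent palladium far faster than the (Z)-vinyl bromide.

Step 15
Reactants: 25 tetraene
Product: 26 diol: 25 with both triethylsilyl ethers cleaved (C3 primary and C6 secondary hydroxyl free)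
Conditions: HF·pyridine, pyridine, THF, 0 °C
Reagents that add atoms: none
Why: Buffered fluoride cleaves triethylsilyl ethers much faster than the hindered secondary TBS ether and the TBDPS ether.

Step 16
Reactants: 26 diol
Product: 27 keto aldehyde: C3 formyl group and (Z)-3-bromopropenoyl group (C6 ketone) cis on the oxirane
Conditions: (COCl)2, DMSO, CH2Cl2, −78 °C; iPr2NEt, −78 to −40 °C
Reagents that add atoms: none
Why: Swern oxidation activates both hydroxyls before base is added, so the new aldehyde cannot be trapped as a lactol by the C6 hydroxyl, and the hindered amine should not add to the β-bromoenone.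

Step 17
Reactants: 27 keto aldehyde
Product: 29 (4-hydroxy-5,6-epoxycyclohex-2-enone core) 5-hydroxy-6-[C1'–C12' chain, C1' as TBS ether, C12' as TBDPS ether]-7-oxabicyclo[4.1.0]hept-3-en-2-one with the C3 hydroxyl anti to the oxirane oxygen, via alkenylchromium 28 (not isolated)
Conditions: CrCl2 (8 equiv), NiCl2 (2 mol%), degassed DMSO/THF, rt, 0.005 M; aqueous work-up
Reagents that add atoms: none
Why: Zerovalent nickel, formed from NiCl2 and CrCl2, inserts into the activated C2–Br bond of the (Z)-β-bromoenone and passes the alkenyl group to trivalent chromium, and the alkenylchromium 28 adds to the aldehyde carbon C3 (intramolecular Nozaki–Hiyama–Kishi reaction). The closest known reaction type is the NiCl2/CrCl2-mediated closure of halo-alkenyl aldehydes to cycloalkenols, including β-haloenone donors. The cyclohexenone ring closes in a 6-exo-trig mode on the C3=O group, which is possible because the oxirane holds C3 and C6 cis on C4 and C5 and the Z alkene turns C2 toward C3. The new stereocentre C3 is controlled by the adjacent oxirane carbon C4: in the dipole-minimised transition state the aldehyde C=O points away from the oxirane C4–O bond, so the C3–O bond should end up anti to the oxirane oxygen and syn to C1', as in the target. The step needs chemoselectivity for the C–Br bond over the epoxy ketone, the aldehyde and the tetraene, which the activated vinylogous acyl bromide and the mild nickel/chromium pair should secure, and ring closure over intermolecular coupling, which high dilution secures. Loss of alkene geometry in the β-metallated enone would be harmless, because only the Z form can reach C3.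

Step 18
Reactants: 29 epoxy enone
Product: 30 29 with a hydroxymethyl group (C7) on C1
Conditions: aqueous CH2O, DMAP, THF/H2O, rt
Reagents that add atoms: formaldehyde, C=O
Why: Morita–Baylis–Hillman reaction: the amine adds reversibly to C2, the C1 enolate is trapped by formaldehyde and the amine is expelled, a reaction type known for cyclohexenones and epoxycyclohexenones.

Step 19
Reactants: 30 hydroxymethyl enone
Product: 31 C7 acetate of 30
Conditions: Ac2O (1.1 equiv), 2,4,6-collidine, CH2Cl2, −20 °C
Reagents that add atoms: acetic anhydride, CC(=O)OC(C)=O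
Why: The primary allylic alcohol is acylated faster than the secondary C3 hydroxyl, which is flanked by the quaternary oxirane carbon.

Step 20
Reactants: 31 bis-silyl ether acetate
Product: 32 [(1R,5S,6R)-5-hydroxy-6-[(1S,2E,4E,6E,10Z)-1,12-dihydroxy-3,7,11-trimethyldodeca-2,4,6,10-tetraen-1-yl]-2-oxo-7-oxabicyclo[4.1.0]hept-3-en-3-yl]methyl acetate (CNP0305847.1)
Conditions: HF·pyridine, pyridine, THF, 0 °C to rt
Reagents that add atoms: none
Why: Buffered fluoride cleaves both silyl ethers under conditions that should spare the allylic acetate, the epoxy enone and the tetraene.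

**Compound list**

1 | 4-pentyn-1-ol | C#CCCCO | starting material
2 | methyl 2-[bis(2,2,2-trifluoroethoxy)phosphoryl]propanoate | COC(=O)C(C)P(=O)(OCC(F)(F)F)OCC(F)(F)F | starting material
3 | 4-pentynal | C#CCCC=O | intermediate (not isolated)
4 | methyl (Z)-2-methylhept-2-en-6-ynoate | C#CCC/C=C(/C)C(=O)OC | intermediate
5 | (Z)-2-methylhept-2-en-6-yn-1-ol | C#CCC/C=C(/C)CO | intermediate
6 | tert-butyl{[(Z)-2-methylhept-2-en-6-yn-1-yl]oxy}diphenylsilane | C#CCC/C=C(/C)CO[Si](c1ccccc1)(c1ccccc1)C(C)(C)C | intermediate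
7 | [(1E,5Z)-7-(tert-butyldiphenylsilyloxy)-2,6-dimethylhepta-1,5-dien-1-yl]dimethylalane | C[Al](C)/C=C(\C)CC/C=C(/C)CO[Si](c1ccccc1)(c1ccccc1)C(C)(C)C | intermediate (not isolated)
8 | tert-butyl{[(2Z,6E)-7-iodo-2,6-dimethylhepta-2,6-dien-1-yl]oxy}diphenylsilane | I/C=C(\C)CC/C=C(/C)CO[Si](c1ccccc1)(c1ccccc1)C(C)(C)C | intermediate
9 | (E)-1,2-bis(tributylstannyl)ethene | CCCC[Sn](CCCC)(CCCC)/C=C/[Sn](CCCC)(CCCC)CCCC | starting material
10 | tributyl[(1E,3E,7Z)-9-(tert-butyldiphenylsilyloxy)-4,8-dimethylnona-1,3,7-trien-1-yl]stannane | CCCC[Sn](CCCC)(CCCC)/C=C/C=C(\C)CC/C=C(/C)CO[Si](c1ccccc1)(c1ccccc1)C(C)(C)C | intermediate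
11 | tert-butyl{[(2Z,6E,8E)-9-iodo-2,6-dimethylnona-2,6,8-trien-1-yl]oxy}diphenylsilane | I/C=C/C=C(\C)CC/C=C(/C)CO[Si](c1ccccc1)(c1ccccc1)C(C)(C)C | intermediate
12 | ethyl (Z)-3-bromoprop-2-enoate | CCOC(=O)/C=C\Br | starting material
13 | ethyl propiolate | CCOC(=O)C#C | starting material
14 | (Z)-3-bromoprop-2-enal | O=C/C=C\Br | intermediate (not isolated)
15 | ethyl (Z)-6-bromo-4-hydroxyhex-5-en-2-ynoate (racemic) | CCOC(=O)C#CC(O)/C=C\Br | intermediate
16 | ethyl (Z)-6-bromo-4-(triethylsilyloxy)hex-5-en-2-ynoate | CCOC(=O)C#CC(O[Si](CC)(CC)CC)/C=C\Br | intermediate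
17 | but-2-ynal | CC#CC=O | starting material
18 | ethyl 6-bromo-2-(diisobutylalumanyl)-4-(triethylsilyloxy)hexa-2,5-dienoate (Al and H cis on C4=C5; 5Z) | CCOC(=O)/C(=C\C(O[Si](CC)(CC)CC)/C=C\Br)[Al](CC(C)C)CC(C)C | intermediate (not isolated)
19 | ethyl (2Z,5Z)-6-bromo-2-(1-hydroxybut-2-yn-1-yl)-4-(triethylsilyloxy)hexa-2,5-dienoate | CCOC(=O)/C(=C\C(O[Si](CC)(CC)CC)/C=C\Br)C(O)C#CC | intermediate (not isolated)
20 | (2E,5Z)-6-bromo-2-(1-hydroxybut-2-yn-1-yl)-4-(triethylsilyloxy)hexa-2,5-dien-1-ol | OC/C(=C\C(O[Si](CC)(CC)CC)/C=C\Br)C(O)C#CC | intermediate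
21 | (2E,5Z)-6-bromo-2-(1-hydroxybut-2-yn-1-yl)-1,4-bis(triethylsilyloxy)hexa-2,5-diene | CC[Si](CC)(CC)OC/C(=C\C(O[Si](CC)(CC)CC)/C=C\Br)C(O)C#CC | intermediate
22 | (S)-1-{(2S,3S)-3-[(Z)-3-bromo-1-(triethylsilyloxy)prop-2-enyl]-2-[(triethylsilyloxy)methyl]oxiran-2-yl}but-2-yn-1-ol | CC[Si](CC)(CC)OC[C@@]1([C@@H](O)C#CC)O[C@H]1C(O[Si](CC)(CC)CC)/C=C\Br | intermediate
23 | C1'-O-TBS ether of 22 | CC[Si](CC)(CC)OC[C@@]1([C@@H](O[Si](C)(C)C(C)(C)C)C#CC)O[C@H]1C(O[Si](CC)(CC)CC)/C=C\Br | intermediate
24 | (Z)-C3'-pinacolboronate from 23 | CC[Si](CC)(CC)OC[C@@]1([C@@H](O[Si](C)(C)C(C)(C)C)/C=C(\C)B2OC(C)(C)C(C)(C)O2)O[C@H]1C(O[Si](CC)(CC)CC)/C=C\Br | intermediate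
25 | tetraene bis(triethylsilyl) ether | CC[Si](CC)(CC)OC[C@@]1([C@@H](O[Si](C)(C)C(C)(C)C)/C=C(C)/C=C/C=C(\C)CC/C=C(/C)CO[Si](c2ccccc2)(c2ccccc2)C(C)(C)C)O[C@H]1C(O[Si](CC)(CC)CC)/C=C\Br | intermediate
26 | C3,C6-diol | OC[C@@]1([C@@H](O[Si](C)(C)C(C)(C)C)/C=C(C)/C=C/C=C(\C)CC/C=C(/C)CO[Si](c2ccccc2)(c2ccccc2)C(C)(C)C)O[C@H]1C(O)/C=C\Br | intermediate
27 | (Z)-β-bromoenone epoxy aldehyde | O=C[C@@]1([C@@H](O[Si](C)(C)C(C)(C)C)/C=C(C)/C=C/C=C(\C)CC/C=C(/C)CO[Si](c2ccccc2)(c2ccccc2)C(C)(C)C)O[C@H]1C(=O)/C=C\Br | intermediate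
28 | (Z)-alkenylchromium dichloride from 27 | O=C[C@@]1([C@@H](O[Si](C)(C)C(C)(C)C)/C=C(C)/C=C/C=C(\C)CC/C=C(/C)CO[Si](c2ccccc2)(c2ccccc2)C(C)(C)C)O[C@H]1C(=O)/C=C\[Cr](Cl)Cl | intermediate (not isolated)
29 | cyclised 4-hydroxy-5,6-epoxycyclohex-2-enone | C1=C[C@H](O)[C@@]2([C@@H](O[Si](C)(C)C(C)(C)C)/C=C(C)/C=C/C=C(\C)CC/C=C(/C)CO[Si](c3ccccc3)(c3ccccc3)C(C)(C)C)O[C@H]2C1=O | intermediate
30 | 2-(hydroxymethyl) enone | OCC1=C[C@H](O)[C@@]2([C@@H](O[Si](C)(C)C(C)(C)C)/C=C(C)/C=C/C=C(\C)CC/C=C(/C)CO[Si](c3ccccc3)(c3ccccc3)C(C)(C)C)O[C@H]2C1=O | intermediate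
31 | 2-(acetoxymethyl) enone bis-silyl ether | CC(=O)OCC1=C[C@H](O)[C@@]2([C@@H](O[Si](C)(C)C(C)(C)C)/C=C(C)/C=C/C=C(\C)CC/C=C(/C)CO[Si](c3ccccc3)(c3ccccc3)C(C)(C)C)O[C@H]2C1=O | intermediate
32 | CNP0305847.1 | CC(=O)OCC1=C[C@H](O)[C@@]2([C@@H](O)/C=C(C)/C=C/C=C(\C)CC/C=C(/C)CO)O[C@H]2C1=O | target

**Count and risks**

Total step count: 20. Longest linear sequence: 14 (steps 7–20).

Steps most likely to fail:

Step 17. Divalent chromium may reductively open the α,β-epoxy ketone before or after closure, in competition with nickel-mediated activation of the C–Br bond, and facial control at C3 may be eroded. The fallback closes the same C2–C3 bond before C6 is a ketone. It sets out from 25: the primary triethylsilyl ether alone is cleaved (PPTS, MeOH, −10 °C) to the primary alcohol F1. Dess–Martin oxidation gives the aldehyde F2; C6 is still a silyl ether, so no lactol can form. Nozaki–Hiyama–Kishi closure of the unactivated (Z)-vinyl bromide (CrCl2, NiCl2, DMF) gives the cyclohexenol silyl ether F3. HF·pyridine frees the C6 hydroxyl to give the enediol F4. MnO2 should then oxidise the less hindered allylic alcohol at C6 in preference to the C3 carbinol next to the quaternary oxirane carbon, which comes back to the route at 29.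

Step 9. The hydride may reduce the ynoate in a 1,2 sense, and the alkene geometry may be lost through an aluminium allenolate before the aldol step. The fallback sets out from 16: Pd(PPh3)4-catalysed syn hydrostannation with Bu3SnH gives the α-stannyl acrylate F5. Iodine converts it with retention into the α-iodo acrylate F6. An intermolecular Nozaki–Hiyama–Kishi coupling of F6 with 17 (CrCl2, NiCl2, DMSO; the C–I bond reacts before the C–Br bond) comes back to the route at 19, which is then isolated and reduced with iBu2AlH to 20.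

Step 11. The alkene carries three allylic C–O bonds and a bulky C5 substituent, so the epoxidation may be slow and the rate difference between the carbinol enantiomers too small; half of the material is lost in any case. The fallback sets C1' first and lets it direct the epoxidation. It sets out from 21: MnO2 oxidises the carbinol to the ynone F7. Corey–Bakshi–Shibata reduction ((R)-2-methyl-CBS-oxazaborolidine, BH3·SMe2, alkyne as the small group) gives the (S)-alcohol F8. Hydroxyl-directed epoxidation with VO(acac)2 and tBuOOH, erythro-selective because of the A(1,2) interaction with the CH2OSiEt3 group on C4, comes back to the route at 22.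

**Further compounds**

F1 | step 17 | C3 primary alcohol from 25 (C6 triethylsilyl ether kept) | OC[C@@]1([C@@H](O[Si](C)(C)C(C)(C)C)/C=C(C)/C=C/C=C(\C)CC/C=C(/C)CO[Si](c2ccccc2)(c2ccccc2)C(C)(C)C)O[C@H]1C(O[Si](CC)(CC)CC)/C=C\Br
F2 | step 17 | C3 aldehyde (C6 triethylsilyl ether kept) | O=C[C@@]1([C@@H](O[Si](C)(C)C(C)(C)C)/C=C(C)/C=C/C=C(\C)CC/C=C(/C)CO[Si](c2ccccc2)(c2ccccc2)C(C)(C)C)O[C@H]1C(O[Si](CC)(CC)CC)/C=C\Br
F3 | step 17 | cyclohexenol with free C3 hydroxyl and C6 triethylsilyl ether | C1=C[C@H](O)[C@@]2([C@@H](O[Si](C)(C)C(C)(C)C)/C=C(C)/C=C/C=C(\C)CC/C=C(/C)CO[Si](c3ccccc3)(c3ccccc3)C(C)(C)C)O[C@H]2C1O[Si](CC)(CC)CC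
F4 | step 17 | C3,C6-enediol | C1=C[C@H](O)[C@@]2([C@@H](O[Si](C)(C)C(C)(C)C)/C=C(C)/C=C/C=C(\C)CC/C=C(/C)CO[Si](c3ccccc3)(c3ccccc3)C(C)(C)C)O[C@H]2C1O
F5 | step 9 | ethyl 6-bromo-2-(tributylstannyl)-4-(triethylsilyloxy)hexa-2,5-dienoate (Sn and H cis on C4=C5; 5Z) | CCOC(=O)/C(=C\C(O[Si](CC)(CC)CC)/C=C\Br)[Sn](CCCC)(CCCC)CCCC
F6 | step 9 | ethyl (2E,5Z)-6-bromo-2-iodo-4-(triethylsilyloxy)hexa-2,5-dienoate | CCOC(=O)/C(I)=C\C(O[Si](CC)(CC)CC)/C=C\Br
F7 | step 11 | ynone from oxidation of the C1' carbinol of 21 | CC[Si](CC)(CC)OC/C(=C\C(O[Si](CC)(CC)CC)/C=C\Br)C(=O)C#CC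
F8 | step 11 | (S)-C1' alcohol (single C1' enantiomer of 21) | CC[Si](CC)(CC)OC/C(=C\C(O[Si](CC)(CC)CC)/C=C\Br)[C@@H](O)C#CC
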